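**Plan**

- Rings: A and C are the benzo and pyranone rings of the 3-arylchromone, B its 2-(4-hydroxyphenyl) ring, E the methoxyphenyl link, F and D the pyranone and benzo rings of the 5,7-dihydroxyflavone.
- Cuts: ring F at O1–C2 and C2–C3 (C2 is the ester carbon on ring E, C3 an acetophenone methyl); ring A at C8–C8a, C7–C8, C5–C6 and C4a–C5; ring C back to a deoxybenzoin, an acetyl unit and an oxalate; the deoxybenzoin at the ring E–CH2 bond.
- Enabling feature: on ring A the C5 hydroxyl (peri to the C4 carbonyl) and the C7 methoxyl are meta, C6 and C8 carry hydrogen, and C4a–C8a is a C=C bond of a 4-pyranone. C5 can therefore be a ketene carbon, C6–C7 methoxyacetylene and C8 a diazo carbon, with the two oxygens differentiated from the start.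
- Forward order: ring E is joined to the ring B ketone, ring C is closed as a 4-pyranone acid, ring A is annulated onto it, ring F is closed from the ring E ester and a protected phloroacetophenone (which brings ring D), and three benzyl ethers are removed last.
- Stereochemistry: the target has no stereocentre and no stereogenic double bond, so nothing has to be controlled.

Key step: step 7

Remark: metal enolates, phenoxides, the sodium acetylide and keto–enol tautomers are treated as forms of the numbered compounds and carry no number of their own; methoxyacetylene is made within the route because it is not a dependable catalogue item.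

Shorthand: Pyr = 6-[4-(benzyloxy)phenyl]-5-[2-methoxy-5-(methoxycarbonyl)phenyl]-4-oxo-4H-pyran-2-yl; the ring carbon next to its point of attachment is pyranone C3–H.

**Route**

Step 1
Reactants: 1 1-[4-(benzyloxy)phenyl]ethanone; 2 methyl 3-bromo-4-methoxybenzoate
Product: 3 methyl 3-{2-[4-(benzyloxy)phenyl]-2-oxoethyl}-4-methoxybenzoate
Conditions: Pd2(dba)3 (1.5 mol%), Xantphos (3.6 mol%), K3PO4, toluene, 80 °C
Reagents that add atoms: none
Why: Palladium-catalysed α-arylation of an aryl methyl ketone enolate (oxidative addition of 2 to zerovalent palladium, enolate transfer, reductive elimination) with the mild base K3PO4 should spare the methyl ester, and the ortho-methoxy group of 2 hinders a second arylation.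

Step 2
Reactants: 3 methyl 3-{2-[4-(benzyloxy)phenyl]-2-oxoethyl}-4-methoxybenzoate
Product: 4 methyl 3-{1-[4-(benzyloxy)phenyl]-1,3-dioxobutan-2-yl}-4-methoxybenzoate (racemic, enolisable)
Conditions: AcCl, MgBr2·OEt2, i-Pr2NEt, CH2Cl2, 0 °C → rt
Reagents that add atoms: acetyl chloride, CC(Cl)=O
Why: Soft-enolisation C-acylation, in which MgBr2 and the amine generate the magnesium enolate of the acidic benzylic ketone and acetylation goes to carbon because the product is held as a chelated magnesium 1,3-diketonate.

Step 3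
Reactants: 4 methyl 3-{1-[4-(benzyloxy)phenyl]-1,3-dioxobutan-2-yl}-4-methoxybenzoate; 5 di-tert-butyl oxalate
Product: 6 tert-butyl 6-[4-(benzyloxy)phenyl]-5-[2-methoxy-5-(methoxycarbonyl)phenyl]-2,4,6-trioxohexanoate (drawn as the triketone, present as enols)
Conditions: LiN(i-Pr)2 (2.2 equiv), THF, −78 → −30 °C; 5 (1.3 equiv), −78 → 0 °C; 1 M HCl, 0 °C
Reagents that add atoms: none
Why: Claisen condensation of a 1,3-diketone dianion, in which the only acidic site left after the central C–H is the acetyl methyl, so this more reactive terminal carbanion should attack the oxalate once while the low temperature keeps the amide base off the anisate ester.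

Step 4
Reactants: 6 tert-butyl 6-[4-(benzyloxy)phenyl]-5-[2-methoxy-5-(methoxycarbonyl)phenyl]-2,4,6-trioxohexanoate
Product: 8 Pyr-carboxylic acid (6-[4-(benzyloxy)phenyl]-5-[2-methoxy-5-(methoxycarbonyl)phenyl]-4-oxo-4H-pyran-2-carboxylic acid), via pyranone tert-butyl ester 7 (not isolated)
Conditions: CF3CO2H/CH2Cl2 (1:1), rt
Reagents that add atoms: none
Why: Acid-catalysed cyclodehydration of the 1,3,5-tricarbonyl chain (enol oxygen of the aryl ketone onto the α-keto ester carbonyl, loss of water) closes ring C as a 4-pyranone, and acidolysis of the tert-butyl ester with loss of isobutene frees the pyranone carboxyl alone, the methyl ester and the benzyl ether being stable to CF3CO2H at room temperature.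

Step 5
Reactants: 8 Pyr-carboxylic acid
Product: 10 2-diazo-1-Pyr-ethanone (pyranonyl diazomethyl ketone), via acid chloride 9 (not isolated)
Conditions: (COCl)2, cat. DMF, CH2Cl2, 0 °C → rt; concentrate; CH2N2 (3 equiv), Et2O/THF, 0 °C
Reagents that add atoms: diazomethane, C=[N+]=[N-]
Why: Acylation of diazomethane by an acid chloride (first stage of an Arndt–Eistert sequence), a reaction known for chromone- and pyranone-2-carbonyl chlorides, with the excess diazomethane taking up the HCl as chloromethane.

Step 6
Reactants: 11 2-chloro-1,1-dimethoxyethane (chloroacetaldehyde dimethyl acetal)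
Product: 13 methoxyacetylene (collected by distillation into toluene at −78 °C), via 1-chloro-2-methoxyethene 12 (not isolated)
Conditions: NaNH2 (3 equiv), liq. NH3, −33 °C; NH3 evaporated; saturated aq. NaCl, −20 °C; distil
Reagents that add atoms: none
Why: Twofold base-induced elimination from a chloroacetal with NaNH2 in liquid ammonia (methanol first, then HCl) is the standard preparation of alkoxyacetylenes, the product being released from its sodium acetylide on aqueous quench.

Step 7
Reactants: 10 2-diazo-1-Pyr-ethanone; 13 methoxyacetylene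
Product: 17 methyl 3-{2-[4-(benzyloxy)phenyl]-5-hydroxy-7-methoxy-4-oxo-4H-chromen-3-yl}-4-methoxybenzoate, via pyranonylketene 14 (not isolated), via methoxycyclobutenone 15 (not isolated), via dienylketene 16 (not isolated)
Conditions: 13 (5 equiv), 450 nm LEDs, toluene (0.02 M), 20 °C, sealed vessel; then 80 °C
Reagents that add atoms: none
Why: Proposed new method: excitation of the diazo ketone should expel N2 and shift pyranone C2 to the carbene carbon (Wolff rearrangement, C8–C8a) to give vinylketene 14, whose carbonyl carbon is attacked by the nucleophilic CH terminus of 13 in a (2+2) cycloaddition (C5–C6 and C7–C8) to cyclobutenone 15, and warming opens 15 by four-electron electrocyclic cleavage to dienylketene 16, which closes onto pyranone C3 (C4a–C5) and enolises. The closest known reaction type is the Danheiser benzannulation of aryl, heteroaryl and cycloalkenyl diazomethyl ketones with alkoxy- and siloxyalkynes; the untested element is a 4-pyranone C2=C3 bond as the vinyl component, which should behave like the enol-ether double bond of the furyl cases. Ring A is the only ring closed, by a thermal six-electron disrotatory electrocyclisation of 16 that is made irreversible by tautomerisation to the C5 phenol hydrogen-bonded to the C4 carbonyl. No stereocentre is created, since the sp3 carbon of racemic 15 and that of the dienone tautomer are lost on the way to the arene. The step needs one (2+2) regiochemistry, which the polarisation of the ynol ether secures by placing its oxygen-bearing carbon at C7 and the ketene carbon at C5, and it needs the diazo ketone to react in preference to the photolabile pyranone and cis-stilbene chromophores, which irradiation in the visible, where only the diazo ketone is expected to absorb, should secure. Methoxyacetylene has no β-hydrogen for retro-ene loss, unlike ethoxyacetylene, and should therefore tolerate the 80 °C stage.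

Step 8
Reactants: 18 1-(2,4,6-trihydroxyphenyl)ethanone
Product: 19 1-[2,4-bis(benzyloxy)-6-hydroxyphenyl]ethanone
Conditions: BnBr (2.1 equiv), K2CO3, DMF, rt
Reagents that add atoms: benzyl bromide, BrCc1ccccc1
Why: Williamson etherification under mild base alkylates the C4 hydroxyl and one ortho hydroxyl, the remaining ortho hydroxyl being chelated to the acetyl carbonyl and therefore the least reactive.

Step 9
Reactants: 17 methyl 3-{2-[4-(benzyloxy)phenyl]-5-hydroxy-7-methoxy-4-oxo-4H-chromen-3-yl}-4-methoxybenzoate; 19 1-[2,4-bis(benzyloxy)-6-hydroxyphenyl]ethanone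
Product: 20 1-[2,4-bis(benzyloxy)-6-hydroxyphenyl]-3-(3-{2-[4-(benzyloxy)phenyl]-5-hydroxy-7-methoxy-4-oxo-4H-chromen-3-yl}-4-methoxyphenyl)propane-1,3-dione
Conditions: 19 (2 equiv), LiN(SiMe3)2 (5.5 equiv), THF, −78 °C; then 17, −78 °C → rt; 1 M HCl
Reagents that add atoms: none
Why: Crossed Claisen condensation of the dilithiated 2-hydroxyacetophenone (phenoxide enolate) with a methyl aroate, the polyanion route to flavone 1,3-diketones; 17 reacts as its C5 phenoxide, which deactivates ring C towards conjugate attack, and deprotonation of the diketone formed drives the equilibrium.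

Step 10
Reactants: 20 the 1,3-diketone of step 9
Product: 21 3-{5-[5,7-bis(benzyloxy)-4-oxo-4H-chromen-2-yl]-2-methoxyphenyl}-2-[4-(benzyloxy)phenyl]-5-hydroxy-7-methoxy-4H-chromen-4-one
Conditions: p-TsOH·H2O (20 mol%), toluene, 90 °C
Reagents that add atoms: none
Why: Acid-catalysed cyclodehydration of an o-hydroxyaryl 1,3-diketone closes ring F (the phenol oxygen adds to the ring E-side carbonyl and water is lost), the final stage of a Baker–Venkataraman type flavone synthesis, under conditions that aryl benzyl ethers tolerate.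

Step 11
Reactants: 21 the tribenzyl biflavone of step 10
Product: 22 3-[5-(5,7-dihydroxy-4-oxo-4H-chromen-2-yl)-2-methoxyphenyl]-5-hydroxy-2-(4-hydroxyphenyl)-7-methoxy-4H-chromen-4-one (target)
Conditions: H2 (1 atm), 10% Pd/C, THF/MeOH (1:1), rt
Reagents that add atoms: none
Why: Hydrogenolysis of the three aryl benzyl ethers over Pd/C should leave the methyl ethers and both chromone double bonds intact, since the latter are vinylogous esters that resist hydrogenation at 1 atm and room temperature.

**Compound list**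

1 | 1-[4-(benzyloxy)phenyl]ethanone | CC(=O)c1ccc(OCc2ccccc2)cc1 | starting material
2 | methyl 3-bromo-4-methoxybenzoate | COC(=O)c1ccc(OC)c(Br)c1 | starting material
3 | methyl 3-{2-[4-(benzyloxy)phenyl]-2-oxoethyl}-4-methoxybenzoate | COC(=O)c1ccc(OC)c(CC(=O)c2ccc(OCc3ccccc3)cc2)c1 | intermediate
4 | methyl 3-{1-[4-(benzyloxy)phenyl]-1,3-dioxobutan-2-yl}-4-methoxybenzoate (racemic) | COC(=O)c1ccc(OC)c(C(C(C)=O)C(=O)c2ccc(OCc3ccccc3)cc2)c1 | intermediate
5 | di-tert-butyl oxalate | CC(C)(C)OC(=O)C(=O)OC(C)(C)C | starting material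
6 | tert-butyl 6-[4-(benzyloxy)phenyl]-5-[2-methoxy-5-(methoxycarbonyl)phenyl]-2,4,6-trioxohexanoate (racemic, enolised) | COC(=O)c1ccc(OC)c(C(C(=O)CC(=O)C(=O)OC(C)(C)C)C(=O)c2ccc(OCc3ccccc3)cc2)c1 | intermediate
7 | tert-butyl Pyr-carboxylate (not isolated) | COC(=O)c1ccc(OC)c(-c2c(-c3ccc(OCc4ccccc4)cc3)oc(C(=O)OC(C)(C)C)cc2=O)c1 | intermediate
8 | Pyr-carboxylic acid | COC(=O)c1ccc(OC)c(-c2c(-c3ccc(OCc4ccccc4)cc3)oc(C(=O)O)cc2=O)c1 | intermediate
9 | Pyr-carbonyl chloride (not isolated) | COC(=O)c1ccc(OC)c(-c2c(-c3ccc(OCc4ccccc4)cc3)oc(C(Cl)=O)cc2=O)c1 | intermediate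
10 | 2-diazo-1-Pyr-ethanone | [N-]=[N+]=CC(=O)c1cc(=O)c(-c2cc(C(=O)OC)ccc2OC)c(-c2ccc(OCc3ccccc3)cc2)o1 | intermediate
11 | 2-chloro-1,1-dimethoxyethane | COC(CCl)OC | starting material
12 | 1-chloro-2-methoxyethene, drawn as the Z isomer (not isolated) | CO/C=C\Cl | intermediate
13 | methoxyacetylene | C#COC | intermediate
14 | 2-Pyr-ethenone, the vinylketene (not isolated) | O=C=Cc1cc(=O)c(-c2cc(C(=O)OC)ccc2OC)c(-c2ccc(OCc3ccccc3)cc2)o1 | intermediate
15 | 3-methoxy-4-Pyr-cyclobut-2-en-1-one, racemic (not isolated) | COC1=CC(=O)C1c1cc(=O)c(-c2cc(C(=O)OC)ccc2OC)c(-c2ccc(OCc3ccccc3)cc2)o1 | intermediate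
16 | (3E)-3-methoxy-4-Pyr-buta-1,3-dien-1-one, ketene cis to the pyranone (not isolated) | O=C=C/C(OC)=C\c1cc(=O)c(-c2cc(C(=O)OC)ccc2OC)c(-c2ccc(OCc3ccccc3)cc2)o1 | intermediate
17 | methyl 3-{2-[4-(benzyloxy)phenyl]-5-hydroxy-7-methoxy-4-oxo-4H-chromen-3-yl}-4-methoxybenzoate | COc1cc(O)c2c(=O)c(-c3cc(C(=O)OC)ccc3OC)c(-c3ccc(OCc4ccccc4)cc3)oc2c1 | intermediate
18 | 1-(2,4,6-trihydroxyphenyl)ethanone | CC(=O)c1c(O)cc(O)cc1O | starting material
19 | 1-[2,4-bis(benzyloxy)-6-hydroxyphenyl]ethanone | CC(=O)c1c(O)cc(OCc2ccccc2)cc1OCc1ccccc1 | intermediate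
20 | 1-[2,4-bis(benzyloxy)-6-hydroxyphenyl]-3-(3-{2-[4-(benzyloxy)phenyl]-5-hydroxy-7-methoxy-4-oxo-4H-chromen-3-yl}-4-methoxyphenyl)propane-1,3-dione | COc1cc(O)c2c(=O)c(-c3cc(C(=O)CC(=O)c4c(O)cc(OCc5ccccc5)cc4OCc4ccccc4)ccc3OC)c(-c3ccc(OCc4ccccc4)cc3)oc2c1 | intermediate
21 | 3-{5-[5,7-bis(benzyloxy)-4-oxo-4H-chromen-2-yl]-2-methoxyphenyl}-2-[4-(benzyloxy)phenyl]-5-hydroxy-7-methoxy-4H-chromen-4-one | COc1cc(O)c2c(=O)c(-c3cc(-c4cc(=O)c5c(OCc6ccccc6)cc(OCc6ccccc6)cc5o4)ccc3OC)c(-c3ccc(OCc4ccccc4)cc3)oc2c1 | intermediate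
22 | 3-[5-(5,7-dihydroxy-4-oxo-4H-chromen-2-yl)-2-methoxyphenyl]-5-hydroxy-2-(4-hydroxyphenyl)-7-methoxy-4H-chromen-4-one | COc1cc(O)c2c(=O)c(-c3cc(-c4cc(=O)c5c(O)cc(O)cc5o4)ccc3OC)c(-c3ccc(O)cc3)oc2c1 | target

**Step count and risks**

Total steps: 11. Longest linear sequence: 9 steps (steps 1, 2, 3, 4, 5, 7, 9, 10, 11, from 1 and 2 to 22); steps 6 and 8 are side branches.

Steps most likely to fail:

1. Step 7 (the proposed new method). What may go wrong: light absorption and rearrangement by the pyranone instead of the diazo group, dipolar cycloaddition of the diazo ketone to the ynol ether before nitrogen is lost, or a dienylketene that does not close onto the pyranone carbon. Fallback (known chemistry, ring A brought in as a preformed arene), setting out from 3 and returning at 17: 3 is C-acylated under the conditions of step 2 with 2,6-difluoro-4-methoxybenzoyl chloride, made from the commercial acid and (COCl)2, to give methyl 3-{1-[4-(benzyloxy)phenyl]-3-(2,6-difluoro-4-methoxyphenyl)-1,3-dioxopropan-2-yl}-4-methoxybenzoate F1. K2CO3 in DMF at 80 °C should then close ring C by intramolecular SNAr displacement of one fluoride by the enolate oxygen, giving methyl 3-{2-[4-(benzyloxy)phenyl]-5-fluoro-7-methoxy-4-oxo-4H-chromen-3-yl}-4-methoxybenzoate F2. The remaining fluoride, activated by the peri carbonyl, is exchanged for hydroxyl with acetohydroxamic acid and K2CO3 in DMSO at 80 °C, a hydroxide surrogate that should spare the methyl ester, which gives 17.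

2. Step 3. What may go wrong: incomplete second deprotonation of the diketone, retro-Claisen loss of the acetyl group, or attack of the amide base on the anisate ester. Fallback (ring C built by acylketene addition to an enamine, then side-chain oxidation), setting out from 3 and returning at 8: 3 is condensed with morpholine (TiCl4, toluene) to the enamine methyl 3-{(E)-2-[4-(benzyloxy)phenyl]-2-(morpholin-4-yl)ethenyl}-4-methoxybenzoate F3. Heating F3 with 2,2,6-trimethyl-4H-1,3-dioxin-4-one in toluene at 110 °C (acetylketene C-acylation, ring closure and loss of morpholine on acidic work-up) should give methyl 3-{2-[4-(benzyloxy)phenyl]-6-methyl-4-oxo-4H-pyran-3-yl}-4-methoxybenzoate F4. SeO2 in dioxane at reflux oxidises the pyranone methyl group to the aldehyde methyl 3-{2-[4-(benzyloxy)phenyl]-6-formyl-4-oxo-4H-pyran-3-yl}-4-methoxybenzoate F5, and Pinnick oxidation (NaClO2, NaH2PO4, 2-methyl-2-butene, t-BuOH/H2O) then gives 8.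

3. Step 9. What may go wrong: slow addition of the enolate to the electron-rich anisate ester, quenching of the enolate by proton transfer, or conjugate attack on ring C. Fallback (the acyl group delivered intramolecularly), setting out from 17 and returning at 20: 17 is saponified (LiOH, THF/H2O, rt) to 3-{2-[4-(benzyloxy)phenyl]-5-hydroxy-7-methoxy-4-oxo-4H-chromen-3-yl}-4-methoxybenzoic acid F6. F6 is coupled with 19 (2 equiv, EDC·HCl, DMAP, CH2Cl2; the peri-chelated C5 hydroxyl of F6 is the poorer nucleophile) to 2-acetyl-3,5-bis(benzyloxy)phenyl 3-{2-[4-(benzyloxy)phenyl]-5-hydroxy-7-methoxy-4-oxo-4H-chromen-3-yl}-4-methoxybenzoate F7. Baker–Venkataraman rearrangement (KOH, pyridine, 50 °C) then moves the aroyl group from oxygen to the acetyl carbon and gives 20.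

**Further compounds**

F1 | step 7 | methyl 3-{1-[4-(benzyloxy)phenyl]-3-(2,6-difluoro-4-methoxyphenyl)-1,3-dioxopropan-2-yl}-4-methoxybenzoate (racemic) | COC(=O)c1ccc(OC)c(C(C(=O)c2ccc(OCc3ccccc3)cc2)C(=O)c2c(F)cc(OC)cc2F)c1
F2 | step 7 | methyl 3-{2-[4-(benzyloxy)phenyl]-5-fluoro-7-methoxy-4-oxo-4H-chromen-3-yl}-4-methoxybenzoate | COc1cc(F)c2c(=O)c(-c3cc(C(=O)OC)ccc3OC)c(-c3ccc(OCc4ccccc4)cc3)oc2c1
F3 | step 3 | methyl 3-{(E)-2-[4-(benzyloxy)phenyl]-2-(morpholin-4-yl)ethenyl}-4-methoxybenzoate | COC(=O)c1ccc(OC)c(/C=C(/N2CCOCC2)c2ccc(OCc3ccccc3)cc2)c1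
F4 | step 3 | methyl 3-{2-[4-(benzyloxy)phenyl]-6-methyl-4-oxo-4H-pyran-3-yl}-4-methoxybenzoate | COC(=O)c1ccc(OC)c(-c2c(-c3ccc(OCc4ccccc4)cc3)oc(C)cc2=O)c1
F5 | step 3 | methyl 3-{2-[4-(benzyloxy)phenyl]-6-formyl-4-oxo-4H-pyran-3-yl}-4-methoxybenzoate | COC(=O)c1ccc(OC)c(-c2c(-c3ccc(OCc4ccccc4)cc3)oc(C=O)cc2=O)c1
F6 | step 9 | 3-{2-[4-(benzyloxy)phenyl]-5-hydroxy-7-methoxy-4-oxo-4H-chromen-3-yl}-4-methoxybenzoic acid | COc1cc(O)c2c(=O)c(-c3cc(C(=O)O)ccc3OC)c(-c3ccc(OCc4ccccc4)cc3)oc2c1
F7 | step 9 | 2-acetyl-3,5-bis(benzyloxy)phenyl 3-{2-[4-(benzyloxy)phenyl]-5-hydroxy-7-methoxy-4-oxo-4H-chromen-3-yl}-4-methoxybenzoate | COc1cc(O)c2c(=O)c(-c3cc(C(=O)Oc4cc(OCc5ccccc5)cc(OCc5ccccc5)c4C(C)=O)ccc3OC)c(-c3ccc(OCc4ccccc4)cc3)oc2c1
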